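## The problem

Hispidulin 7-sulfate (25) is a flavone: a chromen-4-one in which ring A and ring C share the C4a–C8a bond, with a 4-hydroxyphenyl group (ring B) on C2. It has no stereocentre, so the whole difficulty is regiochemical. Ring A carries three neighbouring oxygens in three different states (free hydroxyl on C5, methyl ether on C6, hydrogen sulfate on C7) next to a single hydrogen on C8, and a fourth phenol on ring B has to stay free. The aryl hydrogen sulfate is the fragile group: acid and heat remove it and it makes the molecule very polar, so it must go on late, on O7 only, and be followed only by mild, non-acidic chemistry. The 5-hydroxyl is hydrogen-bonded to the C4 carbonyl and is inert to sulfating agents, so at that stage only O7 and O4' need different treatment. O5 and O8a, however, both flank C4a, and closing ring C through the wrong one would give the 8-methoxy isomer. The feature that opens a way round aromatic substitution is the pattern of ring A itself: oxygen on C5, C6, C7 and C8a, hydrogen on C8 and the acyl carbon C4 on C4a. Cutting C4a–C8a turns this ring into a dienylketene whose C8a–C8–C7–C6 part is a cyclobutenone derived from squaric acid and whose C5–C4a–C4 part is a β-alkoxyacrylic acid derivative.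

## Retrosynthesis

**Sulfate and last protecting group (25 ⇒ 24 ⇒ 23).** The O7–S bond and the O4'–Si bond are cut first. Sulfating while the 4'-oxygen is still silylated is what makes the reaction selective: in 23 the 5-hydroxyl is chelated and O7 is the only reactive phenol. A silyl ether is preferred on O4' to an acid- or hydrogenolysis-labile group because fluoride removes it without touching a sulfate monoester. The forward steps must stay free of acid until a final cold proton exchange.

**The two ring A protecting groups (23 ⇒ 22 ⇒ 21).** The O7–benzyl and O5–methoxymethyl bonds are cut next. The two groups differ because each arrives with its own building block, not because a selective protection is needed. The acetal on O5 is there to keep that oxygen out of the ring C closure, and it is removed with acid while benzyl still covers O7. Benzyl is then removed by hydrogenolysis, which must spare the silyl ether and the C2–C3 double bond.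

**Ring C (21 ⇒ 19).** The O1–C2 bond is cut to give the o-hydroxyaryl ynone 19. Cutting C2–C3 instead (a 1,3-diketone route) would need extra steps and an acidic dehydration that the acetal on O5 would not survive. The ynone also matches the key step, which delivers ring A with a free phenol exactly at O8a and O5 masked. The forward closure has to be 6-endo and not 5-exo.

**Ring B and C2–C3 (19 ⇒ 15 + 17, 17 ⇒ 16).** The C3–C4 bond is cut, leading to the N-methoxy-N-methylamide 15 and the lithium acetylide 18 of silyl ether 17, itself one step from 4-ethynylphenol (16). This removes ring B and two carbons in one operation. The forward addition has to stop at the ketone and tolerate the free phenol of 15.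

**Ring A (15 ⇒ 12), the key disconnection.** The C4a–C8a bond is cut, which unfolds the benzene ring into the 4-alkenyl-4-methoxycyclobutenone 12 by way of dienylketene 13. Building the same pentasubstituted ring by substitution on a benzene would require four regiochemical decisions on a ring with three similar oxygens. Here every substituent sits where the connectivity of 12 puts it. The precursor has no aromatic ring A at all, only a four-membered ring and one alkene. The forward reaction needs a thermal ring opening with the methoxy group rotating outward, then a 6π closure onto the amide-bearing carbon.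

**The cyclobutenone (12 ⇒ 5 + 9).** The bond between the quaternary ring carbon (future C6) and the alkene carbon (future C5) is cut, together with the O–methyl bond. The fragments are benzyl semisquarate 5 and the β-lithiated form 10 of acrylamide 9. The forward addition must take place at the carbonyl of 5 that is not part of the vinylogous ester, and the resulting alkoxide 11 must be methylated before it can attack the neighbouring amide.

**Building blocks (5 ⇒ 3 ⇒ 1 + 2; 9 ⇒ 6 + 7).** Semisquarate 5 comes from dibenzyl squarate 3 by loss of one benzyloxy group with reduction, and 3 from squaric acid (1) and two molecules of benzyl alcohol (2). Acrylamide 9 comes from N-methoxy-N-methylacetamide (6) by formylation with ethyl formate (7) and O-alkylation of enolate 8. All five starting materials (1, 2, 6, 7, 16) are commercial.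

## Roads not taken

**Alternative 1:** Ring A could be closed at C4a–C5 by a Claisen condensation. The substrate would be the pyranone keto ester A1, in which ring C and ring B already exist and the side chain on C8a carries C8, the C7 ketone, the methoxylated C6 and the C5 ester. Base would fold it to the 5,7-dihydroxy-6-methoxyflavone A2.
- Merits: it is short and biomimetic. There is no question of which oxygen closes ring C, and the 5,7-diol with the 6-methoxy group in place appears in one step, ready for sulfation at O7 with the 4'-benzyl ether removed afterwards. In step count it would probably beat the chosen plan.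
- Weak points: the most acidic site of A1 is the methine between ketone and ester (C6), and its enolate deactivates the very ester that must be attacked. C4a is only weakly nucleophilic and is reached only through the extended enolate from C8. Aldol-type closures and opening of the pyranone by base compete. A1 itself requires a clean C-acylation of a methylpyranone anion.
- Comparison: the chosen plan sets against the shorter sequence a ring closure that is pericyclic and does not depend on which enolate forms.

**Alternative 2:** Ring C could be closed at C4–C4a by intramolecular Friedel–Crafts acylation. The symmetric phenol A3 would be added to an arylpropiolic ester and the product hydrolysed to the (Z)-aryloxycinnamic acid A4. Activation of A4 as a mixed anhydride with (CF3CO)2O should then give the flavone A5.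
- Merits: the symmetry of A3 makes the two ortho positions identical, which removes the regiochemical problem as completely as the chosen plan does. The route is convergent, uses classical reactions, and the 4'-pivalate is orthogonal to benzyl and to the sulfate. In precedent and probably in length it is at least the equal of the chosen plan.
- Weak points: the acid must have the Z geometry. Hot acid anhydride meets two benzyl ethers on a very electron-rich ring, so debenzylation, C-benzylation and ring trifluoroacetylation are risks. The aryl vinyl ether is hydrolytically labile. A3 needs several steps of its own from a trioxygenated benzoate.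
- Comparison: the chosen plan offers no strongly acidic step on the electron-rich ring, and an oxygen pattern that is assembled rather than carved out of a gallate-type arene.

**Alternative 3:** Ring C could be closed at O1–C8a by copper-mediated O-arylation. The enol oxygen of the iodo diketone A6 would displace iodide under CuI, 1,10-phenanthroline and K2CO3 to give the flavone A7.
- Merits: this closure is the most dependable ring-forming step of all four plans, and the iodine marks C8a so that O5 cannot interfere.
- Weak points: the burden moves to A6. Its iodine must sit ortho to the acyl group, at a position activated only by the para methoxy group. The other free position (future C8) is ortho and para to the two acetal oxygens and is where an electrophile would go. The iodine would therefore have to be placed by directed metalation or carried from the start, on a pentasubstituted ring.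
- Comparison: the chosen plan has a less tested key step but avoids every aromatic substitution on ring A.

Key step: step 5

Assumption: the target is taken as the free aryl hydrogen sulfate as drawn; it is liberated from its salt by a cold proton exchange in the last step and should be stored cold, since such acids slowly lose sulfate.

## Route

Step 1
Reactants: 1 squaric acid (3,4-dihydroxycyclobut-3-ene-1,2-dione); 2 benzyl alcohol (two molecules are incorporated)
Product: 3 dibenzyl squarate [3,4-bis(benzyloxy)cyclobut-3-ene-1,2-dione]
Conditions: BnOH (4 equiv), toluene, reflux, Dean–Stark trap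
Reagents that add atoms: benzyl alcohol (the second molecule of 2), OCc1ccccc1
Why: Self-catalysed azeotropic double esterification of the strongly acidic vinylogous diacid, the standard entry to dialkyl squarates; each of the two hydroxyls condenses with one molecule of benzyl alcohol, and removal of the two equivalents of water drives the reaction to the diester.

Step 2
Reactants: 3 dibenzyl squarate
Product: 5 3-(benzyloxy)cyclobut-3-ene-1,2-dione (benzyl semisquarate), via hydroxycyclobutenone 4 (not isolated)
Conditions: LiAlH(OtBu)3, THF, −78 → 0 °C, aq. NH4Cl; crude 4, then conc. HCl (cat.), CH2Cl2, rt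
Reagents that add atoms: none
Why: Mono 1,2-reduction of a squarate carbonyl by the hindered hydride, then acid-promoted ionisation of the carbinol to an alkoxy-stabilised cyclobutenyl cation, addition of water at the oxocarbenium carbon and loss of benzyl alcohol; this carbonyl transposition is the established route from dialkyl squarates to semisquarates.

Step 3
Reactants: 6 N-methoxy-N-methylacetamide; 7 ethyl formate
Product: 9 (E)-N-methoxy-3-(methoxymethoxy)-N-methylprop-2-enamide, via sodium enolate 8 (not isolated)
Conditions: NaN(SiMe3)2, THF, −78 °C; HCO2Et, −78 → 0 °C; evaporate; MOMCl, DMF, 0 °C → rt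
Reagents that add atoms: chloromethyl methyl ether, COCCl
Why: Claisen formylation of the amide enolate, driven by formation of the stabilised formyl enolate, followed by O-alkylation with the hard chloromethyl ether; the open sodium enolate in DMF and the thermodynamic preference of β-alkoxyacrylic derivatives should favour the E ether, and any Z isomer is removed by chromatography.

Step 4
Reactants: 9 (E)-N-methoxy-3-(methoxymethoxy)-N-methylprop-2-enamide; 5 3-(benzyloxy)cyclobut-3-ene-1,2-dione
Product: 12 (E)-3-[2-(benzyloxy)-1-methoxy-4-oxocyclobut-2-en-1-yl]-N-methoxy-3-(methoxymethoxy)-N-methylprop-2-enamide (racemic), via vinyllithium 10 (not isolated), via lithium alkoxide 11 (not isolated)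
Conditions: LiN(iPr)2 (1.1 equiv), THF, −95 °C; 5 in THF, −95 → −78 °C; MeOTf (3 equiv), −78 → −20 °C; Et3N-deactivated silica
Reagents that add atoms: methyl trifluoromethanesulfonate, COS(=O)(=O)C(F)(F)F
Why: Carbonyl-directed β-lithiation of a β-alkoxyacrylic acid derivative gives the chelated vinyllithium with lithium cis to the amide, which fixes the alkene geometry; it adds 1,2 to the more electrophilic carbonyl of the semisquarate (the one outside the vinylogous ester) and the tertiary alkoxide is capped in situ by O-methylation. The quaternary centre is formed racemic and needs no control because step 5 destroys it.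

Step 5
Reactants: 12 (E)-3-[2-(benzyloxy)-1-methoxy-4-oxocyclobut-2-en-1-yl]-N-methoxy-3-(methoxymethoxy)-N-methylprop-2-enamide
Product: 15 4-(benzyloxy)-2-hydroxy-N,5-dimethoxy-6-(methoxymethoxy)-N-methylbenzamide, via dienylketene 13 (not isolated), via cyclohexadienone 14 (not isolated)
Conditions: toluene (0.02 M, degassed), reflux (110 °C)
Reagents that add atoms: none
Why: This is the thermal rearrangement of a 4-alkenylcyclobutenone to a phenol (Moore rearrangement), a known reaction type applied here to an alkenyl group that carries an amide. Heating opens the four-membered ring of 12 by a conrotatory 4π electrocyclic reaction across the bond between the carbonyl carbon and the quaternary carbon, giving dienylketene 13. Ring A then closes by a thermal disrotatory 6π electrocyclisation in which the ketene carbon (C8a) bonds to the amide-bearing alkene carbon (C4a) to give cyclohexadienone 14, and a proton shift from C4a to oxygen makes the ring aromatic. No stereocentre is formed: the quaternary centre of 12 and the sp3 carbon of 14 both end as aromatic carbons. The selectivity needed is torquoselectivity, with the methoxy group rotating outward and the alkenyl group inward, as donor substituents on C4 of cyclobutenones do; since the opening is reversible, a ketene of the wrong geometry returns to 12 and is drained through the productive one. The closure is polarity-matched, the electrophilic ketene carbon meeting the nucleophilic α-carbon of the β-alkoxyacrylamide, and the inward-pointing amide faces only the linear ketene, which has no substituent to clash with. The position of every ring A substituent is set by the connectivity of 12, so no regiochemical choice is made in this step. High dilution and exclusion of oxygen should keep the ketene from dimerising or being captured by the product phenol.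

Step 6
Reactants: 16 4-ethynylphenol
Product: 17 (4-ethynylphenoxy)tri(propan-2-yl)silane
Conditions: TIPSCl, imidazole, DMF, rt
Reagents that add atoms: chlorotri(propan-2-yl)silane, CC(C)[Si](Cl)(C(C)C)C(C)C
Why: Standard imidazole-promoted silylation of a phenol; the bulky triisopropylsilyl ether is chosen to survive organolithium, amine, dilute acid and hydrogenation and to leave with fluoride at the end.

Step 7
Reactants: 17 (4-ethynylphenoxy)tri(propan-2-yl)silane; 15 4-(benzyloxy)-2-hydroxy-N,5-dimethoxy-6-(methoxymethoxy)-N-methylbenzamide
Product: 19 1-[4-(benzyloxy)-2-hydroxy-5-methoxy-6-(methoxymethoxy)phenyl]-3-{4-[(triisopropylsilyl)oxy]phenyl}prop-2-yn-1-one, via lithium acetylide 18 (not isolated)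
Conditions: 17 (3.3 equiv), n-BuLi (3.0 equiv), THF, −78 °C; 15, −78 → 0 °C; cold aq. NH4Cl
Reagents that add atoms: none
Why: Weinreb ketone synthesis with a lithium acetylide; the first equivalent deprotonates the phenol, and the chelated tetrahedral intermediate prevents double addition and keeps the ynone masked until the quench, so it cannot cyclise under the basic conditions.

Step 8
Reactants: 19 1-[4-(benzyloxy)-2-hydroxy-5-methoxy-6-(methoxymethoxy)phenyl]-3-{4-[(triisopropylsilyl)oxy]phenyl}prop-2-yn-1-one
Product: 21 7-(benzyloxy)-6-methoxy-5-(methoxymethoxy)-2-{4-[(triisopropylsilyl)oxy]phenyl}-4H-chromen-4-one, via enaminone 20 (not isolated)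
Conditions: Et2NH (5 equiv), EtOH, 60 °C
Reagents that add atoms: none
Why: Amine-mediated flavone synthesis from an o-hydroxyaryl ynone: conjugate addition of diethylamine gives the enaminone, whose β-carbon is the only electrophilic site, so the phenol closes the six-membered ring by addition–elimination (6-endo overall) and no aurone can form. Only O8a is free, O5 being an acetal, which fixes the ring C regiochemistry.

Step 9
Reactants: 21 7-(benzyloxy)-6-methoxy-5-(methoxymethoxy)-2-{4-[(triisopropylsilyl)oxy]phenyl}-4H-chromen-4-one
Product: 22 7-(benzyloxy)-5-hydroxy-6-methoxy-2-{4-[(triisopropylsilyl)oxy]phenyl}-4H-chromen-4-one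
Conditions: conc. HCl (cat.), MeOH–THF, 40 °C
Reagents that add atoms: none
Why: Acid-catalysed acetal exchange with methanol; the methoxymethyl ether peri to the C4 carbonyl is especially labile, while the aryl triisopropylsilyl ether and the benzyl ether tolerate dilute methanolic acid.

Step 10
Reactants: 22 7-(benzyloxy)-5-hydroxy-6-methoxy-2-{4-[(triisopropylsilyl)oxy]phenyl}-4H-chromen-4-one
Product: 23 5,7-dihydroxy-6-methoxy-2-{4-[(triisopropylsilyl)oxy]phenyl}-4H-chromen-4-one
Conditions: H2 (1 atm), 10% Pd/C, EtOAc–THF, rt
Reagents that add atoms: none
Why: Hydrogenolysis of an aryl benzyl ether; the flavone C2–C3 double bond and the silyl ether are normally untouched under these mild conditions.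

Step 11
Reactants: 23 5,7-dihydroxy-6-methoxy-2-{4-[(triisopropylsilyl)oxy]phenyl}-4H-chromen-4-one
Product: 24 pyridinium 5-hydroxy-6-methoxy-4-oxo-2-{4-[(triisopropylsilyl)oxy]phenyl}-4H-chromen-7-yl sulfate
Conditions: SO3·pyridine (3 equiv), pyridine, rt
Reagents that add atoms: sulfur trioxide–pyridine complex, O=S(=O)([O-])[n+]1ccccc1
Why: O-Sulfation of a phenol with a sulfur trioxide–amine complex; the 7-hydroxyl is the most acidic and the only unhindered, non-chelated phenol, the 5-hydroxyl being held by the hydrogen bond to the C4 carbonyl and the 4'-oxygen being silylated.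

Step 12
Reactants: 24 pyridinium 5-hydroxy-6-methoxy-4-oxo-2-{4-[(triisopropylsilyl)oxy]phenyl}-4H-chromen-7-yl sulfate
Product: 25 hispidulin 7-sulfate [5-hydroxy-2-(4-hydroxyphenyl)-6-methoxy-4-oxo-4H-chromen-7-yl hydrogen sulfate]
Conditions: KHF2 (2.5 equiv), MeOH, rt; then Dowex 50W-X8 (H+ form), MeOH–H2O, 0 °C; freeze-dry
Reagents that add atoms: none
Why: Bifluoride in methanol selectively cleaves phenolic silyl ethers under nearly neutral conditions that a sulfate monoester anion tolerates; cold cation exchange then replaces pyridinium and potassium by a proton to give the free hydrogen sulfate.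

## Compound list

1 | squaric acid (3,4-dihydroxycyclobut-3-ene-1,2-dione) | OC1=C(O)C(=O)C1=O | starting material
2 | benzyl alcohol | OCc1ccccc1 | starting material
3 | dibenzyl squarate, 3,4-bis(benzyloxy)cyclobut-3-ene-1,2-dione | O=C1C(=O)C(OCc2ccccc2)=C1OCc1ccccc1 | intermediate
4 | 2,3-bis(benzyloxy)-4-hydroxycyclobut-2-en-1-one (racemic) | O=C1C(OCc2ccccc2)=C(OCc2ccccc2)C1O | intermediate
5 | 3-(benzyloxy)cyclobut-3-ene-1,2-dione | O=C1C=C(OCc2ccccc2)C1=O | intermediate
6 | N-methoxy-N-methylacetamide | CC(=O)N(C)OC | starting material
7 | ethyl formate | CCOC=O | starting material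
8 | sodium (E)-3-[methoxy(methyl)amino]-3-oxoprop-1-en-1-olate | [Na+].[O-]/C=C/C(=O)N(C)OC | intermediate
9 | (E)-N-methoxy-3-(methoxymethoxy)-N-methylprop-2-enamide | COCO/C=C/C(=O)N(C)OC | intermediate
10 | [(E)-3-[methoxy(methyl)amino]-1-(methoxymethoxy)-3-oxoprop-1-en-1-yl]lithium | [Li]/C(OCOC)=C\C(=O)N(C)OC | intermediate
11 | lithium 2-(benzyloxy)-1-[(E)-3-[methoxy(methyl)amino]-1-(methoxymethoxy)-3-oxoprop-1-en-1-yl]-4-oxocyclobut-2-en-1-olate (racemic) | [Li+].[O-]C1(/C(OCOC)=C\C(=O)N(C)OC)C(OCc2ccccc2)=CC1=O | intermediate
12 | (E)-3-[2-(benzyloxy)-1-methoxy-4-oxocyclobut-2-en-1-yl]-N-methoxy-3-(methoxymethoxy)-N-methylprop-2-enamide (racemic) | O=C1C=C(OCc2ccccc2)C1(OC)/C(OCOC)=C\C(=O)N(C)OC | intermediate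
13 | (2E,4Z)-5-(benzyloxy)-N,4-dimethoxy-3-(methoxymethoxy)-N-methyl-7-oxohepta-2,4,6-trienamide | O=C=C/C(OCc1ccccc1)=C(OC)\C(OCOC)=C/C(=O)N(C)OC | intermediate
14 | 4-(benzyloxy)-N,5-dimethoxy-6-(methoxymethoxy)-N-methyl-2-oxocyclohexa-3,5-diene-1-carboxamide (racemic) | CON(C)C(=O)C1C(=O)C=C(OCc2ccccc2)C(OC)=C1OCOC | intermediate
15 | 4-(benzyloxy)-2-hydroxy-N,5-dimethoxy-6-(methoxymethoxy)-N-methylbenzamide | CON(C)C(=O)c1c(O)cc(OCc2ccccc2)c(OC)c1OCOC | intermediate
16 | 4-ethynylphenol | C#Cc1ccc(O)cc1 | starting material
17 | (4-ethynylphenoxy)tri(propan-2-yl)silane | C#Cc1ccc(O[Si](C(C)C)(C(C)C)C(C)C)cc1 | intermediate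
18 | ({4-[(triisopropylsilyl)oxy]phenyl}ethynyl)lithium | [Li]C#Cc1ccc(O[Si](C(C)C)(C(C)C)C(C)C)cc1 | intermediate
19 | 1-[4-(benzyloxy)-2-hydroxy-5-methoxy-6-(methoxymethoxy)phenyl]-3-{4-[(triisopropylsilyl)oxy]phenyl}prop-2-yn-1-one | O=C(C#Cc1ccc(O[Si](C(C)C)(C(C)C)C(C)C)cc1)c1c(O)cc(OCc2ccccc2)c(OC)c1OCOC | intermediate
20 | (E)-1-[4-(benzyloxy)-2-hydroxy-5-methoxy-6-(methoxymethoxy)phenyl]-3-(diethylamino)-3-{4-[(triisopropylsilyl)oxy]phenyl}prop-2-en-1-one | CCN(CC)/C(=C/C(=O)c1c(O)cc(OCc2ccccc2)c(OC)c1OCOC)c1ccc(O[Si](C(C)C)(C(C)C)C(C)C)cc1 | intermediate
21 | 7-(benzyloxy)-6-methoxy-5-(methoxymethoxy)-2-{4-[(triisopropylsilyl)oxy]phenyl}-4H-chromen-4-one | COc1c(OCc3ccccc3)cc2oc(-c4ccc(O[Si](C(C)C)(C(C)C)C(C)C)cc4)cc(=O)c2c1OCOC | intermediate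
22 | 7-(benzyloxy)-5-hydroxy-6-methoxy-2-{4-[(triisopropylsilyl)oxy]phenyl}-4H-chromen-4-one | COc1c(OCc3ccccc3)cc2oc(-c4ccc(O[Si](C(C)C)(C(C)C)C(C)C)cc4)cc(=O)c2c1O | intermediate
23 | 5,7-dihydroxy-6-methoxy-2-{4-[(triisopropylsilyl)oxy]phenyl}-4H-chromen-4-one | COc1c(O)cc2oc(-c3ccc(O[Si](C(C)C)(C(C)C)C(C)C)cc3)cc(=O)c2c1O | intermediate
24 | pyridinium 5-hydroxy-6-methoxy-4-oxo-2-{4-[(triisopropylsilyl)oxy]phenyl}-4H-chromen-7-yl sulfate | COc1c(OS(=O)(=O)[O-])cc2oc(-c3ccc(O[Si](C(C)C)(C(C)C)C(C)C)cc3)cc(=O)c2c1O.c1cc[nH+]cc1 | intermediate
25 | hispidulin 7-sulfate, 5-hydroxy-2-(4-hydroxyphenyl)-6-methoxy-4-oxo-4H-chromen-7-yl hydrogen sulfate | COc1c(OS(=O)(=O)O)cc2oc(-c3ccc(O)cc3)cc(=O)c2c1O | target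

## Step count and risks

Total step count: 12. Longest linear sequence: 10 steps (steps 1, 2, 4, 5, 7, 8, 9, 10, 11, 12, from squaric acid 1). Steps 3 and 6 are side branches.

**Step 5 (key step).** The most likely failure is slow or unselective opening of the crowded methyl ether, so that dimerisation or capture of the ketene competes with closure onto the inward-pointing, amide-substituted carbon. The fallback moves the methylation to after the ring construction and uses the substrate type for which the rearrangement is best documented.
- It sets out from lithium alkoxide 11 (made from 5 and 10 as in step 4) and returns at 15.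
- Alkoxide 11 is protonated at −78 °C with aqueous NH4Cl instead of being methylated. This gives the tertiary alcohol (E)-3-[2-(benzyloxy)-1-hydroxy-4-oxocyclobut-2-en-1-yl]-N-methoxy-3-(methoxymethoxy)-N-methylprop-2-enamide F1.
- The hydroxyl group is the stronger outward-rotating donor. Heating F1 in degassed toluene should therefore give the hydroquinone 4-(benzyloxy)-2,5-dihydroxy-N-methoxy-6-(methoxymethoxy)-N-methylbenzamide F2.
- F2 is kept under argon and methylated with MeI (1 equiv) and K2CO3 in acetone. This should occur at the hydroxyl that is not hydrogen-bonded to the amide, giving 15.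

**Step 4.** Three processes threaten it: self-condensation of the vinyllithium on the amide carbonyl, base-induced fragmentation of the N-methoxy group, and lactonisation of the alkoxide onto the cis amide before it is methylated. The fallback replaces the amide by a morpholine amide, which has no N–O bond and is a poorer acceptor for the alkoxide.
- It sets out from 5 and 7 and returns at 19.
- Commercial 1-(morpholin-4-yl)ethan-1-one F3 is formylated with 7 and O-alkylated with MOMCl as in step 3, giving (E)-3-(methoxymethoxy)-1-(morpholin-4-yl)prop-2-en-1-one F4.
- Lithiation of F4, addition to 5 and methylation as in step 4 give 3-(benzyloxy)-4-methoxy-4-[(E)-1-(methoxymethoxy)-3-(morpholin-4-yl)-3-oxoprop-1-en-1-yl]cyclobut-2-en-1-one F5.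
- Thermolysis as in step 5 gives [4-(benzyloxy)-2-hydroxy-5-methoxy-6-(methoxymethoxy)phenyl](morpholin-4-yl)methanone F6.
- F6 reacts with acetylide 18 in the known ketone synthesis from morpholine amides to give 19.

**Step 7.** The twisted amide, flanked by a phenoxide and an acetal, may not accept the acetylide, and the recovered phenol amide may then be degraded by the excess base. The fallback passes through the far more electrophilic aldehyde.
- It sets out from 15 and returns at 19.
- Reduction of 15 with LiAlH4 (THF, −78 → 0 °C), where the small hydride and the chelated intermediate stop at the aldehyde stage, gives 4-(benzyloxy)-2-hydroxy-5-methoxy-6-(methoxymethoxy)benzaldehyde F7.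
- Addition of acetylide 18 gives the racemic alcohol 1-[4-(benzyloxy)-2-hydroxy-5-methoxy-6-(methoxymethoxy)phenyl]-3-{4-[(triisopropylsilyl)oxy]phenyl}prop-2-yn-1-ol F8.
- Oxidation of F8 with MnO2 in CH2Cl2 gives 19.

**Step 1.** Under hot, strongly acidic conditions benzyl alcohol may self-etherify and benzylate the solvent faster than the second esterification proceeds. The fallback replaces the equilibrium esterification by acylation chemistry.
- It sets out from 1 and returns at 3.
- Squaric acid 1 is converted with oxalyl chloride and catalytic DMF into 3,4-dichlorocyclobut-3-ene-1,2-dione F9.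
- F9 is treated with two equivalents of 2 and Et3N in CH2Cl2 at 0 °C to give 3.

## Further compounds

F1 | step 5 | (E)-3-[2-(benzyloxy)-1-hydroxy-4-oxocyclobut-2-en-1-yl]-N-methoxy-3-(methoxymethoxy)-N-methylprop-2-enamide (racemic) | O=C1C=C(OCc2ccccc2)C1(O)/C(OCOC)=C\C(=O)N(C)OC
F2 | step 5 | 4-(benzyloxy)-2,5-dihydroxy-N-methoxy-6-(methoxymethoxy)-N-methylbenzamide | CON(C)C(=O)c1c(O)cc(OCc2ccccc2)c(O)c1OCOC
F3 | step 4 | 1-(morpholin-4-yl)ethan-1-one | CC(=O)N1CCOCC1
F4 | step 4 | (E)-3-(methoxymethoxy)-1-(morpholin-4-yl)prop-2-en-1-one | COCO/C=C/C(=O)N1CCOCC1
F5 | step 4 | 3-(benzyloxy)-4-methoxy-4-[(E)-1-(methoxymethoxy)-3-(morpholin-4-yl)-3-oxoprop-1-en-1-yl]cyclobut-2-en-1-one (racemic) | O=C1C=C(OCc2ccccc2)C1(OC)/C(OCOC)=C\C(=O)N3CCOCC3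
F6 | step 4 | [4-(benzyloxy)-2-hydroxy-5-methoxy-6-(methoxymethoxy)phenyl](morpholin-4-yl)methanone | O=C(c1c(O)cc(OCc2ccccc2)c(OC)c1OCOC)N3CCOCC3
F7 | step 7 | 4-(benzyloxy)-2-hydroxy-5-methoxy-6-(methoxymethoxy)benzaldehyde | O=Cc1c(O)cc(OCc2ccccc2)c(OC)c1OCOC
F8 | step 7 | 1-[4-(benzyloxy)-2-hydroxy-5-methoxy-6-(methoxymethoxy)phenyl]-3-{4-[(triisopropylsilyl)oxy]phenyl}prop-2-yn-1-ol (racemic) | OC(C#Cc1ccc(O[Si](C(C)C)(C(C)C)C(C)C)cc1)c1c(O)cc(OCc2ccccc2)c(OC)c1OCOC
F9 | step 1 | 3,4-dichlorocyclobut-3-ene-1,2-dione | O=C1C(=O)C(Cl)=C1Cl
A1 | alternative 1 | methyl 4-{6-[4-(benzyloxy)phenyl]-4-oxo-4H-pyran-2-yl}-2-methoxy-3-oxobutanoate (racemic) | COC(=O)C(OC)C(=O)Cc1cc(=O)cc(-c2ccc(OCc3ccccc3)cc2)o1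
A2 | alternative 1 | 2-[4-(benzyloxy)phenyl]-5,7-dihydroxy-6-methoxy-4H-chromen-4-one | COc1c(O)cc2oc(-c3ccc(OCc4ccccc4)cc3)cc(=O)c2c1O
A3 | alternative 2 | 3,5-bis(benzyloxy)-4-methoxyphenol | COc1c(OCc2ccccc2)cc(O)cc1OCc1ccccc1
A4 | alternative 2 | (2Z)-3-[3,5-bis(benzyloxy)-4-methoxyphenoxy]-3-{4-[(2,2-dimethylpropanoyl)oxy]phenyl}prop-2-enoic acid | OC(=O)/C=C(\Oc1cc(OCc2ccccc2)c(OC)c(OCc2ccccc2)c1)c1ccc(OC(=O)C(C)(C)C)cc1
A5 | alternative 2 | 4-[5,7-bis(benzyloxy)-6-methoxy-4-oxo-4H-chromen-2-yl]phenyl pivalate | COc1c(OCc2ccccc2)cc2oc(-c3ccc(OC(=O)C(C)(C)C)cc3)cc(=O)c2c1OCc1ccccc1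
A6 | alternative 3 | 1-[4-(benzyloxy)phenyl]-3-[2-iodo-5-methoxy-4,6-bis(methoxymethoxy)phenyl]propane-1,3-dione | COCOc1cc(I)c(C(=O)CC(=O)c2ccc(OCc3ccccc3)cc2)c(OCOC)c1OC
A7 | alternative 3 | 2-[4-(benzyloxy)phenyl]-6-methoxy-5,7-bis(methoxymethoxy)-4H-chromen-4-one | COCOc1cc2oc(-c3ccc(OCc4ccccc4)cc3)cc(=O)c2c(OCOC)c1OC
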